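- I had no rate constants for this flask, so I began from the two earlier runs, where I took the mean of the four readings for each product.

| setting | noon | spring | flask |
|---|---|---|---|
| solid substrate | 0.34 M | 0.75 M | 0.50 M |
| remark | run made earlier | run made earlier |  |
| time |  |  | 20 h |

| run | time / h | side product A / % | target / % | solid substrate / % |
|---|---|---|---|---|
| noon | 1.50 | 66.4 | 3.5 | 0 |
| noon | 4.00 | 66.2 | 3.3 | 0 |
| noon | 8.00 | 66.0 | 3.4 | 0.5 |
| noon | 20.0 | 66.3 | 3.6 | 0.2 |
| spring | 1.50 | 62.8 | 3.4 | 0 |
| spring | 4.00 | 62.4 | 3.2 | 0.1 |
| spring | 8.00 | 62.1 | 3.4 | 0 |
| spring | 20.0 | 62.5 | 3.6 | 0 |

(readings scatter by 0.3 percentage points)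

1. share of side product A in side product A plus target at 12 min
2. share of side product A in side product A plus target at 2.0 h
3. share of side product A in side product A plus target at 20 h
4. which of side product A and target there is more of at 20 h

- solid, in amounts per volume of the solution: solid substrate
- the numbers in the tables scatter with a standard deviation of 0.3 percentage points
- at the start none of the solid substrate is in solution

- The noon run held 66.2 % side product A and 3.45 % target; the spring run held 62.5 % and 3.40 %.
- These numbers seem not to go together: the spring run's two products sum to 3.8 percentage points less than the noon run's, yet the share of side product A moves only from 95.0 % to 94.8 %, a shift smaller than the scatter of one reading.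
- A ratio clears this up: if a loss lowers both products by one factor, that factor cancels in the share.
- I therefore carried the end share S, the mean of the two runs' shares of side product A in side product A plus target, 94.9 %.
- This flask's 0.50 M lies between the two charges, so I committed to S at 2.0 h and 20 h, with side product A ahead of target.
- The readings begin at 1.50 h, later than 12 min, so S told me nothing about that time.
- The forecast gave 95 % (90 % to 97.5 %) at 12 min, 95 % at 2.0 h and 95 % at 20 h, with side product A ahead, expecting that “parallel pathways keep a constant ratio”, whereas I gave no figure for 12 min.
- This flask gave 78.5 % at 12 min, 94.9 % at 2.0 h and 94.9 % at 20 h, with side product A ahead; S matched the two later shares, and the early share lay 16 points below it.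

    starting material → intermediate A (k = 2.30 /min)
    intermediate A → intermediate B (k = 0.100 /min)
    intermediate B ⇌ intermediate C (K = 13.0, k = 0.150 /min)
    intermediate C → intermediate D (k = 0.300 /min)
    intermediate B → target (k = 0.0610 /min)
    intermediate D → side product A (k = 1.40 /min)
    starting material + intermediate A → side product B (k = 0.480 /M/min)
    solid substrate ⇌ starting material, rate k8*(cs8 - [starting material]) while solid is left; crystals form when [starting material] > cs8 (solubility = 0.240 M, k = 0.610 /min)
    target ⇌ isomer of the product (K = 6.90, k = 0.400 /min)

- In this flask, half of the dissolving of the solid substrate was done by 2.07 min and half of the turning of intermediate A into intermediate B by 0.157 h, while side product A drew level with target at 0.103 h.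
- Target then stood at 3.45 % at 2.00 h and 3.45 % at 20.0 h.
- For the neighbour flask with 1.2 M of solid substrate, a larger charge than the spring run's 0.75 M, S gives 94.9 % at 20 h.
- The computed neighbour flask gave 94.9 % at 20 h, from 60.0 % side product A and 3.21 % target, and 73.4 % at 12 min.

The earlier runs and the new flask are simulated with made-up constants.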